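Gamma was charged with less E than G and zeta with more, and cedar stands between them with equal charges.

the same everywhere: G 0.010 M
- gamma: E 9.4 mM; run made earlier
- zeta: E 13 mM; run made earlier
- eta: E 23 mM; run made earlier
- cedar: E 10.0 mM; time 15 h
- elm: E 20.0 mM; time 15 h

| run | time / h | Z / % | Q / % | D / % | G / % | L / % |
|---|---|---|---|---|---|---|
| gamma | 1.33 | 45.6 | 7.1 | 24.4 | 18.1 | 1.7 |
| gamma | 3.00 | 56.7 | 8.1 | 29.8 | 6.9 | 2.4 |
| gamma | 6.00 | 58.2 | 5.5 | 28.9 | 8.6 | 0 |
| gamma | 15.0 | 56.6 | 1.9 | 32.9 | 8.9 | 0 |
| zeta | 4.00 | 46.1 | 11.5 | 42.3 | 1.5 | 0.1 |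
| zeta | 8.00 | 49.4 | 6.6 | 45.2 | 0 | 0 |
| zeta | 12.0 | 47.0 | 4.4 | 48.5 | 0 | 0.7 |
| zeta | 15.0 | 47.4 | 3.8 | 48.3 | 0.5 | 2.0 |
| eta | 1.33 | 24.5 | 17.7 | 51.3 | 1.0 | 2.3 |
| eta | 3.00 | 27.0 | 16.6 | 56.6 | 1.4 | 1.8 |
| eta | 6.00 | 25.8 | 11.2 | 61.4 | 0.7 | 0.3 |
| eta | 15.0 | 28.1 | 5.4 | 69.0 | 0 | 0 |

(readings scatter by 1 percentage point)

* which of these there is most of at the end, counted by the G in it, cedar (G / Z / D / Q / L)
* which of these there is most of at the end, counted by the G in it, elm (G / Z / D / Q / L)
* the largest of these amounts at the end, in percent of the G charged, cedar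
* the largest of these amounts at the end, in percent of the G charged, elm



We take two ways to Z in cedar. The cheap way draws a straight line through Z at the last readings of gamma and zeta, which gives 55.1% at the charge of cedar.

The second way writes the balance of E, the limiting reagent in gamma. If each G that reacts takes one E, gamma must keep the difference of its charges as G, and it keeps somewhat more, 8.9% at the last reading. That excess leaves 3.09% of the charged E in gamma as the loss share, the part of E that never takes up a G. With the scatter of 1 percentage point it is a rough reading. In cedar the charges are equal, so the G left is the loss share again, 3.09%. The ratio (D + Q)/Z, read along the same line, is 0.696, so Z is 57.2%.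

The ways part by about 2.1 points, and we trust the balance. The straight line cheats: G left is a broken line, which falls as E rises up to equal charges and then lies near zero, as zeta's 0.5% shows.

For elm, with E in excess, we take G as gone. The ratio between zeta and eta gives Z near 31.4%, and D leads.

The forecast names Z at 55.5% for cedar and D at 64% for elm. It reads cedar thus: “About 7% of G remains, so Z is about 55%”. Our reckoning has G at 3.09% instead, and Z at 57.2%, higher than the forecast's 55.5%.

Cedar ends with Z first at 58.6% and elm with D first at 64.6%, as the forecast named them.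

    G + E → L (k = 2.12 /M/min)
    G + E → Z, rate k2*[G] as long as [E] is above zero (k = 0.0136 /min)
    E → X (k = 7.02 × 10⁻⁴ /min)
    L → D (k = 0.0538 /min)
    L ⇌ Q (K = 8.66, k = 0.0215 /min)

Cedar keeps 2.71% of its G with E at 0%, against 3.09% from the loss share. In a flask like elm but charged with E at 0.0050 M, the same share gives 51.5% of the G left, and that flask holds 50.5%. Z leads in cedar because of the path from G + E to Z: with that path taken away, D in cedar goes from 36.2% to 83.8%.

(Readings and results are simulated from invented constants; scatter was added.)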